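Readings and results were computed with constants of no real substance; noise was put on by code.

**The amounts.** Cedar, maple and birch are charged with 0.10 M of starting material and differ in free catalyst, and I must say how that charge is shared among starting material, target and side product at the end.

| setting | Wednesday's | Thursday's | cedar | maple | birch |
|---|---|---|---|---|---|
| starting material | 0.10 M | 0.10 M | 0.10 M | 0.10 M | 0.10 M |
| free catalyst | 0.11 mM | 1.4 mM | 0.20 mM | 0.60 mM | 1.8 mM |
| remark | run made earlier | run made earlier |  |  |  |
| time |  |  | 12 h | 12 h | 12 h |

- Wednesday's (time / h: target / %, starting material / %, side product / %): 0.833: 3.5, 89.5, 7.0; 2.50: 7.9, 72.7, 19.3; 4.00: 11.8, 59.3, 28.3; 6.00: 15.3, 47.4, 38.5; 10.0: 17.6, 30.4, 51.7; 12.0: 18.3, 25.4, 56.7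
- Thursday's (time / h: target / %, starting material / %, side product / %): 0.833: 12.2, 81.0, 6.7; 2.50: 25.6, 57.6, 16.4; 4.00: 31.1, 44.8, 24.0; 6.00: 33.1, 36.3, 31.1; 10.0: 30.0, 27.7, 41.6; 12.0: 28.2, 24.6, 47.1

(each reading ± 0.5 percentage points)

* which of these there is most of at the end, counted by the starting material in it, cedar (starting material / side product / target)
* which of these there is most of at the end, counted by the starting material in it, maple (starting material / side product / target)
* which of these there is most of at the end, counted by the starting material in it, birch (starting material / side product / target)
* the largest of these amounts at the end, in percent of the starting material charged, cedar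
* the largest of these amounts at the end, in percent of the starting material charged, maple
* the largest of these amounts at the end, in percent of the starting material charged, birch

- steps thought possible: starting material + free catalyst <-> free catalyst + target; free catalyst -> spent catalyst; 2 free catalyst <-> resting dimer; starting material -> side product

**Side clock.** I take side product to grow at a constant q times the starting material present. Wednesday's gain from 2.50 h to 10.0 h, divided by the area under starting material, gives q = 0.0897 h⁻¹. But might catalyst speed this step? The first readings say not: Thursday shows 6.7% of side product and Wednesday 7.0%.

**Catalyst order.** Thursday's target peaks near 6.00 h, where target over starting material reads K = 0.912; I take this as the equilibrium ratio. The early target gain then gives a pseudo-first-order constant k of 0.0453 h⁻¹ on Wednesday and 0.175 h⁻¹ on Thursday. That is an order in catalyst of 0.531, close to a square root, as if free catalyst stood in balance with resting dimer. Scaling by that root gives birch k = 0.198 h⁻¹.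

**Pool clock.** Once target and starting material move together, their sum, the pool, shrinks at a steady rate λ = q/(1 + r), where r is their ratio. With r = K, λ is 0.0469 h⁻¹. The objection is that the drain acts on starting material, and Thursday's last ratio, 1.15, stands above K. Requiring target to fall at λ gives r = K/(1 − λK/k). For birch, r becomes 1.16, then λ 0.0415 h⁻¹, then r 1.13, and finally the pool clock λ = 0.0422 h⁻¹.

**My reckoning.** The early fast relaxation has rate μ = 0.463 h⁻¹, and the slow part starts from a fraction 0.887 of the pool. So I reckon that birch ends with 46.5% side product, more than its target of 28.4%. Cedar and maple have catalyst between Wednesday's and Thursday's, so I place their side product between 47.1% and 56.7%, and I expect it above target and starting material, as the readings of both runs show it at 12.0 h.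

**The result.** The forecast gives 54.3%, 50% and 46.5% for cedar, maple and birch: “Side product stays largest everywhere”. Cedar, maple and birch end with side product above target and starting material, at 54.0%, 49.5% and 46.4%.

    starting material + free catalyst ⇌ free catalyst + target (K = 0.920, k = 830 M⁻¹ h⁻¹)
    free catalyst → spent catalyst (k = 9.90 × 10⁻⁴ h⁻¹)
    2 free catalyst ⇌ resting dimer, settled at all times (K = 13000 M⁻¹)
    starting material → side product (k = 0.0900 h⁻¹)

**What stands.** In birch the side step uses starting material at 0.44 of the forward rate of the catalysed step alone, the same at 3.99 h as at 12.0 h, and target over starting material ends at 1.12 against my r of 1.13. Carrying birch's pool from 6.00 h with λ to a second flask, birch stopped at 8.0 h, gives 36.0% side product, and that flask holds 36.3%.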